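The molecule is cut at the single bond between two sp2 CH carbons in the middle of the polyene: the terminal CH of the trienyne arm attached to ring A (hydroxycyclohexene) and the CH of the CH=C(CH3) unit of the side chain on ring B (the ylidenebutenolide). A final Stille coupling joins an unprotected (E,E,E)-trienylstannane to an unprotected alkenyl bromide that already carries ring B and epoxide ring C, completing the whole conjugated chromophore with retention of every alkene geometry. The step exploits that the bromide carbon is a vinylogous beta position of the ring B lactone carbonyl, which activates it for oxidative addition; both halves come from one actinol-derived enol triflate.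

Key step: step 19

Remark: (4R,6R)-actinol, (2E)-3-methylpent-2-en-4-yn-1-ol, diethyl prop-2-yn-1-ylphosphonate, furan-2(5H)-one and methacrolein are taken as commercial; anions made with a base just before the electrophile is added (enolate, phosphonate carbanion) are treated as reagent states without numbers; TBS = tert-butyldimethylsilyl.

Step 1
Reactants: 1 (4R,6R)-4-hydroxy-2,2,6-trimethylcyclohexan-1-one ((−)-actinol)
Product: 2 (4R,6R)-4-[(tert-butyldimethylsilyl)oxy]-2,2,6-trimethylcyclohexan-1-one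
Conditions: TBSCl, imidazole, DMF, rt
Reagents that add atoms: tert-butyldimethylsilyl chloride (TBSCl), CC(C)(C)[Si](C)(C)Cl
Why: Imidazole-promoted silylation (silyl ether protection) masks the secondary hydroxyl for the enolate and organometallic steps and leaves both stereocentres untouched.

Step 2
Reactants: 2 (4R,6R)-4-[(tert-butyldimethylsilyl)oxy]-2,2,6-trimethylcyclohexan-1-one
Product: 3 (4R)-4-[(tert-butyldimethylsilyl)oxy]-2,6,6-trimethylcyclohex-1-en-1-yl trifluoromethanesulfonate
Conditions: LiN(iPr)2, THF, −78 → 0 °C; then PhNTf2, −78 °C → rt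
Reagents that add atoms: N-phenylbis(trifluoromethanesulfonimide) (PhNTf2), O=S(=O)(N(c1ccccc1)S(=O)(=O)C(F)(F)F)C(F)(F)F
Why: The ketone can enolise only toward the methyl-bearing carbon, so enolate O-sulfonylation (enol triflate formation) should give the single tetrasubstituted alkenyl triflate, the C6 stereocentre being erased on purpose.

Step 3
Reactants: 3 (4R)-4-[(tert-butyldimethylsilyl)oxy]-2,6,6-trimethylcyclohex-1-en-1-yl trifluoromethanesulfonate; 4 (2E)-3-methylpent-2-en-4-yn-1-ol
Product: 5 (2E)-5-[(4R)-4-[(tert-butyldimethylsilyl)oxy]-2,6,6-trimethylcyclohex-1-en-1-yl]-3-methylpent-2-en-4-yn-1-ol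
Conditions: Pd(PPh3)4 (cat.), CuI (cat.), iPr2NH, DMF, 45 °C
Reagents that add atoms: none
Why: Sonogashira coupling of the alkenyl triflate with the terminal alkyne of 4 attaches the enyne to ring A, the E trisubstituted alkene being carried over unchanged from 4.

Step 4
Reactants: 5 (2E)-5-[(4R)-4-[(tert-butyldimethylsilyl)oxy]-2,6,6-trimethylcyclohex-1-en-1-yl]-3-methylpent-2-en-4-yn-1-ol
Product: 6 (2E)-5-[(4R)-4-[(tert-butyldimethylsilyl)oxy]-2,6,6-trimethylcyclohex-1-en-1-yl]-3-methylpent-2-en-4-ynal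
Conditions: MnO2, CH2Cl2, rt
Reagents that add atoms: none
Why: Allylic oxidation with MnO2 is selective for the primary allylic alcohol and should give the conjugated enynal without touching the silyl ether or the alkene geometry.

Step 5
Reactants: 7 diethyl prop-2-yn-1-ylphosphonate
Product: 8 diethyl [(2E)-3-(tributylstannyl)prop-2-en-1-yl]phosphonate
Conditions: Bu3SnH, AIBN (cat.), toluene, 85 °C
Reagents that add atoms: tributyltin hydride, CCCC[SnH](CCCC)CCCC
Why: Radical hydrostannation places tin on the terminal alkyne carbon and, through reversible stannyl radical addition with a slight excess of tin hydride, should converge on the E alkenylstannane.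

Step 6
Reactants: 6 (2E)-5-[(4R)-4-[(tert-butyldimethylsilyl)oxy]-2,6,6-trimethylcyclohex-1-en-1-yl]-3-methylpent-2-en-4-ynal; 8 diethyl [(2E)-3-(tributylstannyl)prop-2-en-1-yl]phosphonate
Product: 9 tert-butyldimethyl{[(1R)-3,5,5-trimethyl-4-[(3E,5E,7E)-3-methyl-8-(tributylstannyl)octa-3,5,7-trien-1-yn-1-yl]cyclohex-3-en-1-yl]oxy}silane
Conditions: 8, NaN(SiMe3)2, THF, −78 °C; then 6, −78 → 0 °C
Reagents that add atoms: none
Why: Horner–Wadsworth–Emmons olefination of the enal with the allylic phosphonate carbanion should form the new disubstituted alkene with E selectivity while the E alkenylstannane is retained.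

Step 7
Reactants: 9 tert-butyldimethyl{[(1R)-3,5,5-trimethyl-4-[(3E,5E,7E)-3-methyl-8-(tributylstannyl)octa-3,5,7-trien-1-yn-1-yl]cyclohex-3-en-1-yl]oxy}silane
Product: 10 (1R)-3,5,5-trimethyl-4-[(3E,5E,7E)-3-methyl-8-(tributylstannyl)octa-3,5,7-trien-1-yn-1-yl]cyclohex-3-en-1-ol
Conditions: Bu4NF, THF, 0 °C → rt
Reagents that add atoms: none
Why: Fluoride-mediated desilylation frees the ring A hydroxyl, the alkenylstannane, enyne and triene being inert to Bu4NF.

Step 8
Reactants: 3 (4R)-4-[(tert-butyldimethylsilyl)oxy]-2,6,6-trimethylcyclohex-1-en-1-yl trifluoromethanesulfonate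
Product: 11 methyl (4R)-4-[(tert-butyldimethylsilyl)oxy]-2,6,6-trimethylcyclohex-1-ene-1-carboxylate
Conditions: Pd(OAc)2 (cat.), PPh3, CO (1 atm), MeOH, Et3N, DMF, 70 °C
Reagents that add atoms: carbon monoxide, [C-]#[O+]; methanol, CO
Why: Palladium-catalysed methoxycarbonylation (oxidative addition of zerovalent palladium into the C–O triflate bond, CO insertion, methanolysis) installs the ring-bound carbon that becomes the hydroxymethyl handle.

Step 9
Reactants: 11 methyl (4R)-4-[(tert-butyldimethylsilyl)oxy]-2,6,6-trimethylcyclohex-1-ene-1-carboxylate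
Product: 12 [(4R)-4-[(tert-butyldimethylsilyl)oxy]-2,6,6-trimethylcyclohex-1-en-1-yl]methanol
Conditions: iBu2AlH, CH2Cl2, −78 → 0 °C; aq. potassium sodium tartrate work-up
Reagents that add atoms: none
Why: Hydride reduction of the conjugated ester with iBu2AlH proceeds in 1,2-fashion to the allylic alcohol needed to direct the epoxidation.

Step 10
Reactants: 12 [(4R)-4-[(tert-butyldimethylsilyl)oxy]-2,6,6-trimethylcyclohex-1-en-1-yl]methanol
Product: 13 [(1R,4S,6R)-4-[(tert-butyldimethylsilyl)oxy]-2,2,6-trimethyl-7-oxabicyclo[4.1.0]heptan-1-yl]methanol (epoxide oxygen anti to the silyloxy group)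
Conditions: Ti(OiPr)4 (cat.), D-(−)-diethyl tartrate, tBuOOH, 4 Å molecular sieves, CH2Cl2, −20 °C
Reagents that add atoms: tert-butyl hydroperoxide, CC(C)(C)OO
Why: Sharpless asymmetric epoxidation delivers oxygen from the titanium tartrate complex bound to the allylic hydroxyl, and D-(−)-diethyl tartrate should direct it under reagent control to the ring face anti to the silyloxy group, setting both quaternary epoxide stereocentres in one event.

Step 11
Reactants: 13 [(1R,4S,6R)-4-[(tert-butyldimethylsilyl)oxy]-2,2,6-trimethyl-7-oxabicyclo[4.1.0]heptan-1-yl]methanol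
Product: 14 (1S,4S,6R)-4-[(tert-butyldimethylsilyl)oxy]-2,2,6-trimethyl-7-oxabicyclo[4.1.0]heptane-1-carbaldehyde
Conditions: Pr4N[RuO4] (cat.), N-methylmorpholine N-oxide, 4 Å molecular sieves, CH2Cl2, rt
Reagents that add atoms: none
Why: Ley–Griffith oxidation is neutral and should give the epoxy aldehyde without opening the acid-sensitive epoxide, and the quaternary alpha carbon cannot epimerise.

Step 12
Reactants: 14 (1S,4S,6R)-4-[(tert-butyldimethylsilyl)oxy]-2,2,6-trimethyl-7-oxabicyclo[4.1.0]heptane-1-carbaldehyde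
Product: 15 (1R,4S,6R)-4-[(tert-butyldimethylsilyl)oxy]-1-ethynyl-2,2,6-trimethyl-7-oxabicyclo[4.1.0]heptane
Conditions: dimethyl (1-diazo-2-oxopropyl)phosphonate, K2CO3, MeOH, 0 °C → rt
Reagents that add atoms: dimethyl (1-diazo-2-oxopropyl)phosphonate (Ohira–Bestmann reagent), CC(=O)C(=[N+]=[N-])P(=O)(OC)OC
Why: Seyferth–Gilbert homologation with the Ohira–Bestmann reagent converts the non-enolisable aldehyde into the terminal alkyne under mild carbonate conditions that the epoxide and silyl ether tolerate.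

Step 13
Reactants: 15 (1R,4S,6R)-4-[(tert-butyldimethylsilyl)oxy]-1-ethynyl-2,2,6-trimethyl-7-oxabicyclo[4.1.0]heptane
Product: 16 tributyl{(E)-2-[(1S,4S,6R)-4-[(tert-butyldimethylsilyl)oxy]-2,2,6-trimethyl-7-oxabicyclo[4.1.0]heptan-1-yl]ethenyl}stannane
Conditions: Bu3SnH, PdCl2(PPh3)2 (cat.), THF, 0 °C
Reagents that add atoms: tributyltin hydride, CCCC[SnH](CCCC)CCCC
Why: Palladium-catalysed syn hydrostannation puts tin on the terminal carbon because of the bulky quaternary propargylic centre and so should give the E alkenylstannane.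

Step 14
Reactants: 16 tributyl{(E)-2-[(1S,4S,6R)-4-[(tert-butyldimethylsilyl)oxy]-2,2,6-trimethyl-7-oxabicyclo[4.1.0]heptan-1-yl]ethenyl}stannane
Product: 17 (1R,3S,6S)-1,5,5-trimethyl-6-[(E)-2-(tributylstannyl)ethenyl]-7-oxabicyclo[4.1.0]heptan-3-ol
Conditions: Bu4NF, THF, rt
Reagents that add atoms: none
Why: Fluoride-mediated desilylation frees the ring C hydroxyl, the epoxide and alkenylstannane being stable to Bu4NF.

Step 15
Reactants: 18 furan-2(5H)-one
Product: 19 3-iodofuran-2(5H)-one
Conditions: I2, pyridine, CH2Cl2, 0 °C → rt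
Reagents that add atoms: iodine, II
Why: Iodine/pyridine alpha-iodination of the unsaturated lactone (conjugate addition of pyridine, iodination of the enolate, elimination) installs the more reactive of the two halides needed for the later couplings.

Step 16
Reactants: 20 2-methylprop-2-enal (methacrolein)
Product: 22 (2E)-3-bromo-2-methylprop-2-enal, via 2,3-dibromo-2-methylpropanal 21 (not isolated)
Conditions: Br2, CH2Cl2, −78 → 0 °C; then Et3N, 0 °C → rt
Reagents that add atoms: bromine, BrBr
Why: Bromine addition followed by amine-induced dehydrobromination (addition–elimination) should give the thermodynamically preferred E bromoenal with bromine trans to the formyl group.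

Step 17
Reactants: 19 3-iodofuran-2(5H)-one; 22 (2E)-3-bromo-2-methylprop-2-enal
Product: 25 (5Z)-5-[(2E)-3-bromo-2-methylprop-2-en-1-ylidene]-3-iodofuran-2(5H)-one, via silyloxyfuran 23 (not isolated), via silyl aldol adduct 24 (not isolated)
Conditions: TBSOTf, iPr2NEt, CH2Cl2, 0 °C → rt; then DBU, rt
Reagents that add atoms: none
Why: One-pot vinylogous Mukaiyama aldol addition of the silyloxyfuran through C5 to the aldehyde, then base-induced beta-elimination of silanol (E1cB), should give the thermodynamically favoured Z ylidenebutenolide with the E bromoalkene retained.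

Step 18
Reactants: 17 (1R,3S,6S)-1,5,5-trimethyl-6-[(E)-2-(tributylstannyl)ethenyl]-7-oxabicyclo[4.1.0]heptan-3-ol; 25 (5Z)-5-[(2E)-3-bromo-2-methylprop-2-en-1-ylidene]-3-iodofuran-2(5H)-one
Product: 26 (5Z)-5-[(2E)-3-bromo-2-methylprop-2-en-1-ylidene]-3-[(E)-2-[(1S,4S,6R)-4-hydroxy-2,2,6-trimethyl-7-oxabicyclo[4.1.0]heptan-1-yl]ethenyl]furan-2(5H)-one
Conditions: Pd2(dba)3 (cat.), AsPh3, NMP, rt, dark
Reagents that add atoms: none
Why: Stille coupling relies on the faster oxidative addition of zerovalent palladium into the alpha-iodo lactone C–I bond than into the alkenyl C–Br bond at room temperature, so the E alkenyl group of 17 should be transferred with retention to C3 of ring B only.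

Step 19
Reactants: 10 (1R)-3,5,5-trimethyl-4-[(3E,5E,7E)-3-methyl-8-(tributylstannyl)octa-3,5,7-trien-1-yn-1-yl]cyclohex-3-en-1-ol; 26 (5Z)-5-[(2E)-3-bromo-2-methylprop-2-en-1-ylidene]-3-[(E)-2-[(1S,4S,6R)-4-hydroxy-2,2,6-trimethyl-7-oxabicyclo[4.1.0]heptan-1-yl]ethenyl]furan-2(5H)-one
Product: 27 (5Z)-3-[(E)-2-[(1S,4S,6R)-4-hydroxy-2,2,6-trimethyl-7-oxabicyclo[4.1.0]heptan-1-yl]ethenyl]-5-[(2E,4E,6E,8E)-11-[(4R)-4-hydroxy-2,6,6-trimethylcyclohex-1-en-1-yl]-2,9-dimethylundeca-2,4,6,8-tetraen-10-yn-1-ylidene]furan-2(5H)-one (target)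
Conditions: Pd2(dba)3 (cat.), AsPh3, NMP, 45 °C, dark, argon
Reagents that add atoms: none
Why: Zerovalent palladium inserts into the C–Br bond of 26, the alkenylpalladium bromide takes over the trienyl group of 10 by transmetalation from tin (the sp2 carbon migrates in preference to butyl), and reductive elimination forms the sp2–sp2 single bond between the trienyne terminus and the CH of the methylallylidene chain. The closest known reaction type is the Stille alkenyl–alkenyl cross-coupling of polyenylstannanes with halogenated ylidenebutenolides used for carotenoid-type polyenes. No ring is closed and no stereocentre is created; the four existing stereocentres are remote and untouched. Oxidative addition and transmetalation are stereoretentive, so the E geometry at both coupling carbons is inherited from 10 and 26, and the Z ylidene and the remaining E alkenes are not disturbed. The selectivity needed is cross-coupling at the single carbon–halogen bond without homocoupling or E/Z scrambling, and it is secured by the conjugation of the C–Br carbon through ring B to the lactone carbonyl (a vinylogous beta-bromo enoate), which speeds oxidative addition so that mild heating with the weakly donating AsPh3 ligand should suffice. The neutral, base-free medium is what lets the two free hydroxyls, the vinyl epoxide of ring C and the base-sensitive butenolide go through unprotected.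

Compound list
1 | (4R,6R)-4-hydroxy-2,2,6-trimethylcyclohexan-1-one ((−)-actinol) | O=C1C(C)(C)C[C@H](O)C[C@H]1C | starting material
2 | (4R,6R)-4-[(tert-butyldimethylsilyl)oxy]-2,2,6-trimethylcyclohexan-1-one | O=C1C(C)(C)C[C@H](O[Si](C)(C)C(C)(C)C)C[C@H]1C | intermediate
3 | (4R)-4-[(tert-butyldimethylsilyl)oxy]-2,6,6-trimethylcyclohex-1-en-1-yl trifluoromethanesulfonate | CC1=C(OS(=O)(=O)C(F)(F)F)C(C)(C)C[C@H](O[Si](C)(C)C(C)(C)C)C1 | intermediate
4 | (2E)-3-methylpent-2-en-4-yn-1-ol | C#C/C(C)=C/CO | starting material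
5 | (2E)-5-[(4R)-4-[(tert-butyldimethylsilyl)oxy]-2,6,6-trimethylcyclohex-1-en-1-yl]-3-methylpent-2-en-4-yn-1-ol | CC1=C(C#C/C(C)=C/CO)C(C)(C)C[C@H](O[Si](C)(C)C(C)(C)C)C1 | intermediate
6 | (2E)-5-[(4R)-4-[(tert-butyldimethylsilyl)oxy]-2,6,6-trimethylcyclohex-1-en-1-yl]-3-methylpent-2-en-4-ynal | CC1=C(C#C/C(C)=C/C=O)C(C)(C)C[C@H](O[Si](C)(C)C(C)(C)C)C1 | intermediate
7 | diethyl prop-2-yn-1-ylphosphonate | C#CCP(=O)(OCC)OCC | starting material
8 | diethyl [(2E)-3-(tributylstannyl)prop-2-en-1-yl]phosphonate | CCCC[Sn](CCCC)(CCCC)/C=C/CP(=O)(OCC)OCC | intermediate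
9 | tert-butyldimethyl{[(1R)-3,5,5-trimethyl-4-[(3E,5E,7E)-3-methyl-8-(tributylstannyl)octa-3,5,7-trien-1-yn-1-yl]cyclohex-3-en-1-yl]oxy}silane | CC1=C(C#C/C(C)=C/C=C/C=C/[Sn](CCCC)(CCCC)CCCC)C(C)(C)C[C@H](O[Si](C)(C)C(C)(C)C)C1 | intermediate
10 | (1R)-3,5,5-trimethyl-4-[(3E,5E,7E)-3-methyl-8-(tributylstannyl)octa-3,5,7-trien-1-yn-1-yl]cyclohex-3-en-1-ol | CC1=C(C#C/C(C)=C/C=C/C=C/[Sn](CCCC)(CCCC)CCCC)C(C)(C)C[C@H](O)C1 | intermediate
11 | methyl (4R)-4-[(tert-butyldimethylsilyl)oxy]-2,6,6-trimethylcyclohex-1-ene-1-carboxylate | CC1=C(C(=O)OC)C(C)(C)C[C@H](O[Si](C)(C)C(C)(C)C)C1 | intermediate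
12 | [(4R)-4-[(tert-butyldimethylsilyl)oxy]-2,6,6-trimethylcyclohex-1-en-1-yl]methanol | CC1=C(CO)C(C)(C)C[C@H](O[Si](C)(C)C(C)(C)C)C1 | intermediate
13 | [(1R,4S,6R)-4-[(tert-butyldimethylsilyl)oxy]-2,2,6-trimethyl-7-oxabicyclo[4.1.0]heptan-1-yl]methanol | OC[C@@]12O[C@]1(C)C[C@@H](O[Si](C)(C)C(C)(C)C)CC2(C)C | intermediate
14 | (1S,4S,6R)-4-[(tert-butyldimethylsilyl)oxy]-2,2,6-trimethyl-7-oxabicyclo[4.1.0]heptane-1-carbaldehyde | O=C[C@@]12O[C@]1(C)C[C@@H](O[Si](C)(C)C(C)(C)C)CC2(C)C | intermediate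
15 | (1R,4S,6R)-4-[(tert-butyldimethylsilyl)oxy]-1-ethynyl-2,2,6-trimethyl-7-oxabicyclo[4.1.0]heptane | C#C[C@@]12O[C@]1(C)C[C@@H](O[Si](C)(C)C(C)(C)C)CC2(C)C | intermediate
16 | tributyl{(E)-2-[(1S,4S,6R)-4-[(tert-butyldimethylsilyl)oxy]-2,2,6-trimethyl-7-oxabicyclo[4.1.0]heptan-1-yl]ethenyl}stannane | CCCC[Sn](CCCC)(CCCC)/C=C/[C@@]12O[C@]1(C)C[C@@H](O[Si](C)(C)C(C)(C)C)CC2(C)C | intermediate
17 | (1R,3S,6S)-1,5,5-trimethyl-6-[(E)-2-(tributylstannyl)ethenyl]-7-oxabicyclo[4.1.0]heptan-3-ol | CCCC[Sn](CCCC)(CCCC)/C=C/[C@@]12O[C@]1(C)C[C@@H](O)CC2(C)C | intermediate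
18 | furan-2(5H)-one | O=C1OCC=C1 | starting material
19 | 3-iodofuran-2(5H)-one | O=C1OCC=C1I | intermediate
20 | 2-methylprop-2-enal (methacrolein) | CC(=C)C=O | starting material
21 | 2,3-dibromo-2-methylpropanal (racemic) | CC(Br)(CBr)C=O | intermediate
22 | (2E)-3-bromo-2-methylprop-2-enal | Br/C=C(C)/C=O | intermediate
23 | tert-butyl[(3-iodofuran-2-yl)oxy]dimethylsilane | CC(C)(C)[Si](C)(C)Oc1occc1I | intermediate
24 | 5-[(2E)-3-bromo-1-[(tert-butyldimethylsilyl)oxy]-2-methylprop-2-en-1-yl]-3-iodofuran-2(5H)-one (diastereomer mixture) | CC(C)(C)[Si](C)(C)OC(/C(C)=C/Br)C1OC(=O)C(I)=C1 | intermediate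
25 | (5Z)-5-[(2E)-3-bromo-2-methylprop-2-en-1-ylidene]-3-iodofuran-2(5H)-one | Br/C=C(C)/C=C1C=C(I)C(=O)O/1 | intermediate
26 | (5Z)-5-[(2E)-3-bromo-2-methylprop-2-en-1-ylidene]-3-[(E)-2-[(1S,4S,6R)-4-hydroxy-2,2,6-trimethyl-7-oxabicyclo[4.1.0]heptan-1-yl]ethenyl]furan-2(5H)-one | Br/C=C(C)/C=C1C=C(/C=C/[C@@]23O[C@]2(C)C[C@@H](O)CC3(C)C)C(=O)O/1 | intermediate
27 | (5Z)-3-[(E)-2-[(1S,4S,6R)-4-hydroxy-2,2,6-trimethyl-7-oxabicyclo[4.1.0]heptan-1-yl]ethenyl]-5-[(2E,4E,6E,8E)-11-[(4R)-4-hydroxy-2,6,6-trimethylcyclohex-1-en-1-yl]-2,9-dimethylundeca-2,4,6,8-tetraen-10-yn-1-ylidene]furan-2(5H)-one | CC1=C(C#C/C(C)=C/C=C/C=C/C=C(C)/C=C2C=C(/C=C/[C@@]34O[C@]3(C)C[C@@H](O)CC4(C)C)C(=O)O/2)C(C)(C)C[C@H](O)C1 | target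

Total step count: 19.
Longest linear sequence: 11 steps (steps 1, 2, 8, 9, 10, 11, 12, 13, 14, 18, 19).

Steps most likely to fail

1. Step 19. Oxidative addition into the alkenyl bromide may be too slow at a temperature the polyene tolerates, so that stannane homocoupling, protodestannylation and E/Z isomerisation compete. The fallback inverts the order of the two couplings and puts an iodide at the chain terminus; it sets out from 10 and comes back at 27. 3-Bromofuran-2(5H)-one F1 would be condensed (TBSOTf, iPr2NEt; then DBU, as in step 17) with (2E)-3-iodo-2-methylprop-2-enal F3, itself obtained by MnO2 oxidation of (2E)-3-iodo-2-methylprop-2-en-1-ol F2, to give (5Z)-3-bromo-5-[(2E)-3-iodo-2-methylprop-2-en-1-ylidene]furan-2(5H)-one F4. Stannane 10 would then be coupled at room temperature at the alkenyl iodide of F4 (Stille, same bond as in step 19) to give (5Z)-3-bromo-5-[(2E,4E,6E,8E)-11-[(4R)-4-hydroxy-2,6,6-trimethylcyclohex-1-en-1-yl]-2,9-dimethylundeca-2,4,6,8-tetraen-10-yn-1-ylidene]furan-2(5H)-one F5. A second Stille coupling of F5 at the C3–Br bond with stannane 17 returns to 27.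

2. Step 18. Chemoselectivity may be lost through oxidative addition at the alkenyl bromide as well as at the iodide, leading to double coupling and oligomers. The fallback removes the competing halide by changing the order of events; it sets out from 16 and 19 and comes back at 26. Stille coupling of 16 with 19 would give 3-[(E)-2-[(1S,4S,6R)-4-[(tert-butyldimethylsilyl)oxy]-2,2,6-trimethyl-7-oxabicyclo[4.1.0]heptan-1-yl]ethenyl]furan-2(5H)-one F6. One-pot silyloxyfuran aldol–elimination of F6 with 22 (TBSOTf added slowly to excess iPr2NEt at low temperature to spare the epoxide; then DBU) would give the silyl ether of 26, (5Z)-5-[(2E)-3-bromo-2-methylprop-2-en-1-ylidene]-3-[(E)-2-[(1S,4S,6R)-4-[(tert-butyldimethylsilyl)oxy]-2,2,6-trimethyl-7-oxabicyclo[4.1.0]heptan-1-yl]ethenyl]furan-2(5H)-one F7. Desilylation with pyridine-buffered HF·pyridine returns to 26.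

3. Step 17. The amine bases may add to the beta-bromo enal or to the product by addition–elimination, and the E1cB elimination may give incomplete Z selectivity. The fallback separates carbon–carbon bond formation from alkene formation; it sets out from 19 and 22 and comes back at 25. Compound 19 would be silylated (TBSOTf, Et3N) and 23 isolated; a vinylogous Mukaiyama aldol addition of 23 to 22 with BF3·OEt2 at −78 °C would give the free aldol 5-[(2E)-3-bromo-1-hydroxy-2-methylprop-2-en-1-yl]-3-iodofuran-2(5H)-one F8. After separation of its diastereomers, F8 would be dehydrated by stereospecific anti elimination under Mitsunobu-type conditions (PPh3, diethyl azodicarboxylate) to return to 25.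

Further compounds
F1 | step 19 | 3-bromofuran-2(5H)-one | O=C1OCC=C1Br
F2 | step 19 | (2E)-3-iodo-2-methylprop-2-en-1-ol | OC/C(C)=C/I
F3 | step 19 | (2E)-3-iodo-2-methylprop-2-enal | O=C/C(C)=C/I
F4 | step 19 | (5Z)-3-bromo-5-[(2E)-3-iodo-2-methylprop-2-en-1-ylidene]furan-2(5H)-one | I/C=C(C)/C=C1C=C(Br)C(=O)O/1
F5 | step 19 | (5Z)-3-bromo-5-[(2E,4E,6E,8E)-11-[(4R)-4-hydroxy-2,6,6-trimethylcyclohex-1-en-1-yl]-2,9-dimethylundeca-2,4,6,8-tetraen-10-yn-1-ylidene]furan-2(5H)-one | CC1=C(C#C/C(C)=C/C=C/C=C/C=C(C)/C=C2C=C(Br)C(=O)O/2)C(C)(C)C[C@H](O)C1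
F6 | step 18 | 3-[(E)-2-[(1S,4S,6R)-4-[(tert-butyldimethylsilyl)oxy]-2,2,6-trimethyl-7-oxabicyclo[4.1.0]heptan-1-yl]ethenyl]furan-2(5H)-one | O=C1OCC=C1/C=C/[C@@]23O[C@]2(C)C[C@@H](O[Si](C)(C)C(C)(C)C)CC3(C)C
F7 | step 18 | (5Z)-5-[(2E)-3-bromo-2-methylprop-2-en-1-ylidene]-3-[(E)-2-[(1S,4S,6R)-4-[(tert-butyldimethylsilyl)oxy]-2,2,6-trimethyl-7-oxabicyclo[4.1.0]heptan-1-yl]ethenyl]furan-2(5H)-one | Br/C=C(C)/C=C1C=C(/C=C/[C@@]23O[C@]2(C)C[C@@H](O[Si](C)(C)C(C)(C)C)CC3(C)C)C(=O)O/1
F8 | step 17 | 5-[(2E)-3-bromo-1-hydroxy-2-methylprop-2-en-1-yl]-3-iodofuran-2(5H)-one | OC(/C(C)=C/Br)C1OC(=O)C(I)=C1
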